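**Plan**

- Retrosynthetic cuts: the angelate C–O bond and the C15 oxidation level; C8–OH/C17 back to a C8 ketone; C4–CH2OH (formaldehyde ene) and C5–H (hydrogenation) back to a C4=C5 alkene; ring B at C5–C6; C9–C11 (enolate alkylation); the C10–C9 arm (asymmetric allylation of 2,6-dimethylcyclohexanone).
- Forward: ring A is bought. C10 is made quaternary, the allyl arm is cut down to the C9–C8 ester, the C5 ketone becomes its enol triflate, C9 is alkylated with the C11–C15 iodide, and the ester is turned into a cyclopropanol (C8, C7, C6).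
- Ring B then closes by C5–C6 bond formation: palladium-catalysed ring-opening coupling of the cyclopropanol (a ketone homoenolate, nucleophilic at C6) with the C5 enol triflate. C4/C5, C8 and the ester groups follow.
- Enabling feature: C8, the carbinol carbon of ring B, lies β to C6, so it can be carried as a ketone whose homoenolate carbon is C6. C5 sits between the quaternary C4 and C10 of ring A, so it is engaged as the sp2 carbon of the only enol triflate the C5 ketone can form.
- Stereochemistry: C13 from methyl hydrogen (R)-3-methylglutarate; C10 from the chiral Pd–phosphinooxazoline catalyst; C9 by equilibration next to the C8 ketone (both epimers converge); C4 by ene reaction anti to the C10 methyl; C5 by hydroxyl-directed hydrogenation; C8 by equatorial hydration of the exocyclic alkene; the Z enoate from angelic acid.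

Key step: step 11

Remark: atom numbers C1–C20 are those of the labdane skeleton (ring A = C1–C5 and C10; ring B = C5–C10; C4 bears CH3 and CH2O; C8 bears CH3 and OH; side chain C11–C15). 2,6-Dimethylcyclohexanone, methyl hydrogen (R)-3-methylglutarate and angelic acid are taken as commercial.

**Route**

Step 1
Reactants: 1 2,6-dimethylcyclohexan-1-one (cis/trans mixture)
Product: 3 allyl 2,6-dimethylcyclohex-1-en-1-yl carbonate (racemic at C6), via sodium enolate 2 (not isolated)
Conditions: NaN(SiMe3)2, TMEDA, THF, −78 °C; then allyl chloroformate, −78 °C to rt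
Reagents that add atoms: allyl chloroformate, C=CCOC(=O)Cl
Why: Enol carbonate formation by O-acylation of the tetrasubstituted enolate with a chloroformate; the ketone is symmetric, so only one enolate can form, and no stereocentre of the target is set here.

Step 2
Reactants: 3 allyl 2,6-dimethylcyclohex-1-en-1-yl carbonate
Product: 4 (2S)-2,6-dimethyl-2-(prop-2-en-1-yl)cyclohexan-1-one (mixture of C6 epimers)
Conditions: Pd2(dba)3 (2.5 mol%), (S)-t-BuPHOX (6 mol%), THF, 25 °C
Reagents that add atoms: none
Why: Decarboxylative asymmetric allylic alkylation (Tsuji–Trost type): zerovalent palladium ionizes the allyl carbonate, CO2 is lost and the enolate is C-allylated inside the chiral phosphinooxazoline complex, which should set the quaternary carbon (future C10) as S by analogy with 2-methylcyclohexanone substrates.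

Step 3
Reactants: 4 (2S)-2,6-dimethyl-2-(prop-2-en-1-yl)cyclohexan-1-one
Product: 5 methyl 2-[(1S)-1,3-dimethyl-2-oxocyclohexyl]acetate (mixture of C3 epimers)
Conditions: O3, NaOH, MeOH/CH2Cl2, −78 °C
Reagents that add atoms: ozone, [O-][O+]=O; methanol, CO
Why: Ozonolysis of the terminal alkene in basic methanol (oxidative cleavage with esterification in the same flask) should give the methyl ester directly, the terminal CH2 leaving as formaldehyde and the quaternary centre staying untouched.

Step 4
Reactants: 5 methyl 2-[(1S)-1,3-dimethyl-2-oxocyclohexyl]acetate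
Product: 7 methyl 2-[(1S)-1,3-dimethyl-2-(trifluoromethanesulfonyloxy)cyclohex-2-en-1-yl]acetate, via potassium enolate 6 (not isolated)
Conditions: KN(SiMe3)2, THF, −78 °C; then PhNTf2, −78 to 0 °C
Reagents that add atoms: N-phenylbis(trifluoromethanesulfonimide), O=S(=O)(N(c1ccccc1)S(=O)(=O)C(F)(F)F)C(F)(F)F
Why: Enol triflate formation: the ketone has a single α-hydrogen (at C4, because C10 is quaternary) that is far more acidic than the ester α-hydrogens, so one tetrasubstituted C5 enol triflate should result and the epimeric C4 centre becomes planar.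

Step 5
Reactants: 8 methyl hydrogen (R)-3-methylglutarate [(3R)-5-methoxy-3-methyl-5-oxopentanoic acid]
Product: 9 methyl (3R)-5-hydroxy-3-methylpentanoate
Conditions: BH3·SMe2, THF, 0 °C to rt
Reagents that add atoms: none
Why: Chemoselective borane reduction of a carboxylic acid beside an ester; the stereocentre (future C13) comes from the chiral pool and is not touched.

Step 6
Reactants: 9 methyl (3R)-5-hydroxy-3-methylpentanoate
Product: 10 methyl (3R)-3-methyl-5-[(triisopropylsilyl)oxy]pentanoate
Conditions: iPr3SiCl, imidazole, DMF, rt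
Reagents that add atoms: triisopropylsilyl chloride, CC(C)[Si](Cl)(C(C)C)C(C)C
Why: Silylation of the primary alcohol, done at once to prevent lactonization, gives an ether that should survive strong base, Grignard reagents and Lewis acid.

Step 7
Reactants: 10 methyl (3R)-3-methyl-5-[(triisopropylsilyl)oxy]pentanoate
Product: 11 (3S)-3-methyl-5-[(triisopropylsilyl)oxy]pentan-1-ol
Conditions: LiAlH4, Et2O, 0 °C
Reagents that add atoms: none
Why: Hydride reduction of the ester to the primary alcohol; the stereocentre is untouched and its descriptor changes only through the priority rules.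

Step 8
Reactants: 11 (3S)-3-methyl-5-[(triisopropylsilyl)oxy]pentan-1-ol
Product: 12 {[(3R)-5-iodo-3-methylpentyl]oxy}triisopropylsilane
Conditions: I2, PPh3, imidazole, CH2Cl2, 0 °C
Reagents that add atoms: iodine, [I][I]
Why: Appel-type iodination of a primary alcohol (SN2 displacement of the alkoxyphosphonium ion by iodide).

Step 9
Reactants: 7 methyl 2-[(1S)-1,3-dimethyl-2-(trifluoromethanesulfonyloxy)cyclohex-2-en-1-yl]acetate; 12 {[(3R)-5-iodo-3-methylpentyl]oxy}triisopropylsilane
Product: 14 methyl (2RS,5S)-2-[(1S)-1,3-dimethyl-2-(trifluoromethanesulfonyloxy)cyclohex-2-en-1-yl]-5-methyl-7-[(triisopropylsilyl)oxy]heptanoate, via lithium ester enolate 13 (not isolated)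
Conditions: LiN(iPr)2, THF, −78 °C; then 12, DMPU, −78 to 0 °C
Reagents that add atoms: none
Why: Ester enolate alkylation (SN2) with a primary iodide joins C9 to C11; C9 is accepted as an epimer mixture because it becomes epimerizable next to the C8 ketone and is corrected in step 13.

Step 10
Reactants: 14 methyl (2RS,5S)-2-[(1S)-1,3-dimethyl-2-(trifluoromethanesulfonyloxy)cyclohex-2-en-1-yl]-5-methyl-7-[(triisopropylsilyl)oxy]heptanoate
Product: 15 1-{(1RS,4S)-1-[(1S)-1,3-dimethyl-2-(trifluoromethanesulfonyloxy)cyclohex-2-en-1-yl]-4-methyl-6-[(triisopropylsilyl)oxy]hexyl}cyclopropan-1-ol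
Conditions: EtMgBr (4 equiv), Ti(OiPr)4 (0.5 equiv), THF, 0 °C to rt
Reagents that add atoms: ethylmagnesium bromide, CC[Mg]Br
Why: Kulinkovich cyclopropanation: the titanacyclopropane (iPrO)2Ti(C2H4) made from EtMgBr and Ti(OiPr)4 adds twice to the ester carbonyl, turning C8 into a cyclopropanol carbon that carries C7 and C6, while the silyl ether and the enol triflate should be inert to it.

Step 11
Reactants: 15 1-{(1RS,4S)-1-[(1S)-1,3-dimethyl-2-(trifluoromethanesulfonyloxy)cyclohex-2-en-1-yl]-4-methyl-6-[(triisopropylsilyl)oxy]hexyl}cyclopropan-1-ol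
Product: 17 (1RS,8aS)-5,8a-dimethyl-1-{(3S)-3-methyl-5-[(triisopropylsilyl)oxy]pentyl}-3,4,6,7,8,8a-hexahydronaphthalen-2(1H)-one, via alkylpalladium homoenolate palladacycle 16 (not isolated)
Conditions: Pd(OAc)2 (10 mol%), XPhos (20 mol%), Cs2CO3, toluene, 80 °C
Reagents that add atoms: none
Why: Zerovalent palladium inserts into the C5–OTf bond, the cyclopropanol is bound as a palladium alkoxide, and strain-driven β-carbon elimination opens the three-membered ring to the divalent-palladium ketone homoenolate 16, whose C(sp2)–C(sp3) reductive elimination forms the C5–C6 bond. The closest known reaction type is the palladium-catalysed ring-opening cross-coupling of cyclopropanols with aryl and alkenyl halides or triflates (ketone homoenolate coupling), run here intramolecularly. Ring B closes as a six-membered ring by reductive elimination from a seven-membered palladacycle, both partners being held on the quaternary C10, and the two cyclopropane CH2 groups are equivalent, so only one homoenolate can form. No new stereocentre is created (C5 stays sp2), but the C8 carbonyl that appears makes C9 epimerizable, so the C9 epimers of 15 later converge (step 13) under thermodynamic control to the equatorial side chain. The step needs reductive elimination to outrun β-hydride elimination of the C6–Pd bond and needs a single site of oxidative addition; the bulky biaryl phosphine and the short tether should favour the former, and the C5 ketone of ring A could enolize only toward C4, so only one enol triflate exists.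

Step 12
Reactants: 17 (1RS,8aS)-5,8a-dimethyl-1-{(3S)-3-methyl-5-[(triisopropylsilyl)oxy]pentyl}-3,4,6,7,8,8a-hexahydronaphthalen-2(1H)-one
Product: 18 (1RS,5S,8aS)-5-(hydroxymethyl)-5,8a-dimethyl-1-{(3S)-3-methyl-5-[(triisopropylsilyl)oxy]pentyl}-3,5,6,7,8,8a-hexahydronaphthalen-2(1H)-one
Conditions: (CH2O)n, Me2AlCl (2.5 equiv), CH2Cl2, −78 to 0 °C
Reagents that add atoms: formaldehyde (as paraformaldehyde), C=O
Why: Lewis acid-promoted carbonyl-ene reaction: formaldehyde should bond to C4, the less hindered end of the tetrasubstituted C4=C5 alkene, on the face anti to the C10 methyl, while an allylic hydrogen of C6 (the only ones on the other end) is transferred, so the C4 quaternary centre forms with CH2OH trans to the C10 methyl and the alkene moves to C5=C6.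

Step 13
Reactants: 18 (1RS,5S,8aS)-5-(hydroxymethyl)-5,8a-dimethyl-1-{(3S)-3-methyl-5-[(triisopropylsilyl)oxy]pentyl}-3,5,6,7,8,8a-hexahydronaphthalen-2(1H)-one
Product: 20 (1S,4aS,5S,8aR)-5-(hydroxymethyl)-5,8a-dimethyl-1-{(3S)-3-methyl-5-[(triisopropylsilyl)oxy]pentyl}octahydronaphthalen-2(1H)-one, via C9-epimeric decalone mixture 19 (not isolated)
Conditions: H2 (1 atm), [Ir(cod)(PCy3)(py)]PF6 (5 mol%), CH2Cl2, rt; then NaOMe (cat.), MeOH, rt
Reagents that add atoms: none
Why: Hydroxyl-directed homogeneous hydrogenation: iridium bound to the C4 CH2OH should deliver hydrogen to C5 on the face away from the axial C4 and C10 methyls, giving the trans ring fusion, and the base then equilibrates C9 (α to the C8 ketone) to the equatorial side chain.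

Step 14
Reactants: 20 (1S,4aS,5S,8aR)-5-(hydroxymethyl)-5,8a-dimethyl-1-{(3S)-3-methyl-5-[(triisopropylsilyl)oxy]pentyl}octahydronaphthalen-2(1H)-one
Product: 21 [(1S,4aS,5R,8aS)-1,4a-dimethyl-6-methylidene-5-{(3S)-3-methyl-5-[(triisopropylsilyl)oxy]pentyl}decahydronaphthalen-1-yl]methanol
Conditions: Zn, CH2Br2, TiCl4, THF/CH2Cl2, 0 °C to rt
Reagents that add atoms: dibromomethane, BrCBr
Why: Lombardo–Takai methylenation: the non-basic zinc/titanium methylene reagent should convert the hindered, enolizable C8 ketone into the exocyclic alkene without disturbing C9, and it tolerates the free alcohol.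

Step 15
Reactants: 21 [(1S,4aS,5R,8aS)-1,4a-dimethyl-6-methylidene-5-{(3S)-3-methyl-5-[(triisopropylsilyl)oxy]pentyl}decahydronaphthalen-1-yl]methanol
Product: 23 (1S,2S,4aS,5S,8aR)-5-(hydroxymethyl)-2,5,8a-trimethyl-1-{(3S)-3-methyl-5-[(triisopropylsilyl)oxy]pentyl}decahydronaphthalen-2-ol, via acetoxymercury adduct 22 (not isolated)
Conditions: Hg(OAc)2, THF/H2O, rt; then NaBH4, aq NaOH, 0 °C
Reagents that add atoms: water, O
Why: Markovnikov oxymercuration–demercuration: water should add to the tertiary C8 from the equatorial direction because the axial direction is blocked by the syn-axial C10 methyl, which sets C8 with equatorial OH and axial CH3 as in the target.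

Step 16
Reactants: 23 (1S,2S,4aS,5S,8aR)-5-(hydroxymethyl)-2,5,8a-trimethyl-1-{(3S)-3-methyl-5-[(triisopropylsilyl)oxy]pentyl}decahydronaphthalen-2-ol; 24 angelic acid [(2Z)-2-methylbut-2-enoic acid]
Product: 26 [(1S,4aR,5S,6S,8aS)-6-hydroxy-1,4a,6-trimethyl-5-{(3S)-3-methyl-5-[(triisopropylsilyl)oxy]pentyl}decahydronaphthalen-1-yl]methyl (2Z)-2-methylbut-2-enoate, via mixed anhydride 25 (not isolated)
Conditions: 24, 2,4,6-trichlorobenzoyl chloride, Et3N, toluene, rt; then 23, 80 °C
Reagents that add atoms: none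
Why: Yamaguchi-type esterification through the mixed anhydride, run without DMAP so that the Z alkene of the angelate should not isomerize, acylates only the primary neopentyl alcohol and leaves the tertiary C8 alcohol free.

Step 17
Reactants: 26 [(1S,4aR,5S,6S,8aS)-6-hydroxy-1,4a,6-trimethyl-5-{(3S)-3-methyl-5-[(triisopropylsilyl)oxy]pentyl}decahydronaphthalen-1-yl]methyl (2Z)-2-methylbut-2-enoate
Product: 27 [(1S,4aR,5S,6S,8aS)-6-hydroxy-5-[(3S)-5-hydroxy-3-methylpentyl]-1,4a,6-trimethyldecahydronaphthalen-1-yl]methyl (2Z)-2-methylbut-2-enoate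
Conditions: HF·pyridine, pyridine/THF, 0 °C to rt
Reagents that add atoms: none
Why: Fluoride-mediated cleavage of the primary silyl ether under buffered conditions that should spare the tertiary alcohol and the angelate.

Step 18
Reactants: 27 [(1S,4aR,5S,6S,8aS)-6-hydroxy-5-[(3S)-5-hydroxy-3-methylpentyl]-1,4a,6-trimethyldecahydronaphthalen-1-yl]methyl (2Z)-2-methylbut-2-enoate
Product: 29 (3S)-5-[(1S,2S,4aS,5S,8aR)-2-hydroxy-2,5,8a-trimethyl-5-({[(2Z)-2-methylbut-2-enoyl]oxy}methyl)decahydronaphthalen-1-yl]-3-methylpentanoic acid, via C15 aldehyde 28 (not isolated)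
Conditions: TEMPO (20 mol%), PhI(OAc)2, MeCN/H2O, rt
Reagents that add atoms: water, O
Why: Oxoammonium (TEMPO) oxidation of the primary alcohol through the aldehyde hydrate to the carboxylic acid should leave the tertiary alcohol and the enoate alone and cannot epimerize C13, which is β to the new carbonyl.

**Compound list**

1 | 2,6-dimethylcyclohexan-1-one (cis/trans mixture) | CC1CCCC(C)C1=O | starting material
2 | sodium 2,6-dimethylcyclohex-1-en-1-olate (not isolated) | CC1CCCC(C)=C1[O-].[Na+] | intermediate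
3 | allyl 2,6-dimethylcyclohex-1-en-1-yl carbonate (racemic at C6) | C=CCOC(=O)OC1=C(C)CCCC1C | intermediate
4 | (2S)-2,6-dimethyl-2-(prop-2-en-1-yl)cyclohexan-1-one (C6 epimers) | C=CC[C@]1(C)CCCC(C)C1=O | intermediate
5 | methyl 2-[(1S)-1,3-dimethyl-2-oxocyclohexyl]acetate (C3 epimers) | COC(=O)C[C@]1(C)CCCC(C)C1=O | intermediate
6 | potassium enolate of 5 (not isolated) | COC(=O)C[C@]1(C)CCCC(C)=C1[O-].[K+] | intermediate
7 | methyl 2-[(1S)-1,3-dimethyl-2-(trifluoromethanesulfonyloxy)cyclohex-2-en-1-yl]acetate | COC(=O)C[C@]1(C)CCCC(C)=C1OS(=O)(=O)C(F)(F)F | intermediate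
8 | methyl hydrogen (R)-3-methylglutarate [(3R)-5-methoxy-3-methyl-5-oxopentanoic acid] | COC(=O)C[C@H](C)CC(=O)O | starting material
9 | methyl (3R)-5-hydroxy-3-methylpentanoate | COC(=O)C[C@H](C)CCO | intermediate
10 | methyl (3R)-3-methyl-5-[(triisopropylsilyl)oxy]pentanoate | COC(=O)C[C@H](C)CCO[Si](C(C)C)(C(C)C)C(C)C | intermediate
11 | (3S)-3-methyl-5-[(triisopropylsilyl)oxy]pentan-1-ol | OCC[C@H](C)CCO[Si](C(C)C)(C(C)C)C(C)C | intermediate
12 | {[(3R)-5-iodo-3-methylpentyl]oxy}triisopropylsilane | ICC[C@H](C)CCO[Si](C(C)C)(C(C)C)C(C)C | intermediate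
13 | lithium ester enolate of 7 (not isolated) | COC([O-])=C[C@]1(C)CCCC(C)=C1OS(=O)(=O)C(F)(F)F.[Li+] | intermediate
14 | methyl (2RS,5S)-2-[(1S)-1,3-dimethyl-2-(trifluoromethanesulfonyloxy)cyclohex-2-en-1-yl]-5-methyl-7-[(triisopropylsilyl)oxy]heptanoate (C9 epimers) | COC(=O)C(CC[C@H](C)CCO[Si](C(C)C)(C(C)C)C(C)C)[C@]1(C)CCCC(C)=C1OS(=O)(=O)C(F)(F)F | intermediate
15 | 1-{(1RS,4S)-1-[(1S)-1,3-dimethyl-2-(trifluoromethanesulfonyloxy)cyclohex-2-en-1-yl]-4-methyl-6-[(triisopropylsilyl)oxy]hexyl}cyclopropan-1-ol | OC1(CC1)C(CC[C@H](C)CCO[Si](C(C)C)(C(C)C)C(C)C)[C@]2(C)CCCC(C)=C2OS(=O)(=O)C(F)(F)F | intermediate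
16 | seven-membered C5–Pd–C6 palladacycle, a divalent-palladium ketone homoenolate (phosphine not shown; not isolated) | CC1=C2[Pd]CCC(=O)C(CC[C@H](C)CCO[Si](C(C)C)(C(C)C)C(C)C)[C@]2(C)CCC1 | intermediate
17 | (1RS,8aS)-5,8a-dimethyl-1-{(3S)-3-methyl-5-[(triisopropylsilyl)oxy]pentyl}-3,4,6,7,8,8a-hexahydronaphthalen-2(1H)-one (C4=C5 alkene, C8 ketone, C9 epimers) | CC1=C2CCC(=O)C(CC[C@H](C)CCO[Si](C(C)C)(C(C)C)C(C)C)[C@]2(C)CCC1 | intermediate
18 | (1RS,5S,8aS)-5-(hydroxymethyl)-5,8a-dimethyl-1-{(3S)-3-methyl-5-[(triisopropylsilyl)oxy]pentyl}-3,5,6,7,8,8a-hexahydronaphthalen-2(1H)-one (C5=C6 alkene; CH2OH trans to C10 methyl) | OC[C@@]1(C)CCC[C@]2(C)C1=CCC(=O)C2CC[C@H](C)CCO[Si](C(C)C)(C(C)C)C(C)C | intermediate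
19 | trans-fused decalone, mixture of C9 epimers (not isolated) | OC[C@@]1(C)CCC[C@]2(C)[C@@H]1CCC(=O)C2CC[C@H](C)CCO[Si](C(C)C)(C(C)C)C(C)C | intermediate
20 | (1S,4aS,5S,8aR)-5-(hydroxymethyl)-5,8a-dimethyl-1-{(3S)-3-methyl-5-[(triisopropylsilyl)oxy]pentyl}octahydronaphthalen-2(1H)-one | OC[C@@]1(C)CCC[C@]2(C)[C@@H]1CCC(=O)[C@H]2CC[C@H](C)CCO[Si](C(C)C)(C(C)C)C(C)C | intermediate
21 | [(1S,4aS,5R,8aS)-1,4a-dimethyl-6-methylidene-5-{(3S)-3-methyl-5-[(triisopropylsilyl)oxy]pentyl}decahydronaphthalen-1-yl]methanol | OC[C@@]1(C)CCC[C@]2(C)[C@@H]1CCC(=C)[C@H]2CC[C@H](C)CCO[Si](C(C)C)(C(C)C)C(C)C | intermediate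
22 | C8 tertiary alcohol carrying CH2HgOAc at C17 (not isolated) | OC[C@@]1(C)CCC[C@]2(C)[C@@H]1CC[C@](C[Hg]OC(C)=O)(O)[C@H]2CC[C@H](C)CCO[Si](C(C)C)(C(C)C)C(C)C | intermediate
23 | (1S,2S,4aS,5S,8aR)-5-(hydroxymethyl)-2,5,8a-trimethyl-1-{(3S)-3-methyl-5-[(triisopropylsilyl)oxy]pentyl}decahydronaphthalen-2-ol | OC[C@@]1(C)CCC[C@]2(C)[C@@H]1CC[C@](C)(O)[C@H]2CC[C@H](C)CCO[Si](C(C)C)(C(C)C)C(C)C | intermediate
24 | angelic acid [(2Z)-2-methylbut-2-enoic acid] | C/C=C(/C)C(=O)O | starting material
25 | (2Z)-2-methylbut-2-enoic 2,4,6-trichlorobenzoic anhydride (not isolated) | C/C=C(/C)C(=O)OC(=O)c1c(Cl)cc(Cl)cc1Cl | intermediate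
26 | [(1S,4aR,5S,6S,8aS)-6-hydroxy-1,4a,6-trimethyl-5-{(3S)-3-methyl-5-[(triisopropylsilyl)oxy]pentyl}decahydronaphthalen-1-yl]methyl (2Z)-2-methylbut-2-enoate | C/C=C(/C)C(=O)OC[C@@]1(C)CCC[C@]2(C)[C@@H]1CC[C@](C)(O)[C@H]2CC[C@H](C)CCO[Si](C(C)C)(C(C)C)C(C)C | intermediate
27 | [(1S,4aR,5S,6S,8aS)-6-hydroxy-5-[(3S)-5-hydroxy-3-methylpentyl]-1,4a,6-trimethyldecahydronaphthalen-1-yl]methyl (2Z)-2-methylbut-2-enoate | C/C=C(/C)C(=O)OC[C@@]1(C)CCC[C@]2(C)[C@@H]1CC[C@](C)(O)[C@H]2CC[C@H](C)CCO | intermediate
28 | [(1S,4aR,5S,6S,8aS)-6-hydroxy-1,4a,6-trimethyl-5-[(3S)-3-methyl-5-oxopentyl]decahydronaphthalen-1-yl]methyl (2Z)-2-methylbut-2-enoate (not isolated) | C/C=C(/C)C(=O)OC[C@@]1(C)CCC[C@]2(C)[C@@H]1CC[C@](C)(O)[C@H]2CC[C@H](C)CC=O | intermediate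
29 | (3S)-5-[(1S,2S,4aS,5S,8aR)-2-hydroxy-2,5,8a-trimethyl-5-({[(2Z)-2-methylbut-2-enoyl]oxy}methyl)decahydronaphthalen-1-yl]-3-methylpentanoic acid | C/C=C(/C)C(=O)OC[C@@]1(C)CCC[C@]2(C)[C@@H]1CC[C@](C)(O)[C@H]2CC[C@H](C)CC(=O)O | target

**Step count and risks**

Total step count: 18. Longest linear sequence: 14 steps (steps 1–4 and 9–18 from 1; the branch 5–8 and 9–18 from 8 is equally long).

Steps most likely to fail:

1. Step 11 (key ring closure). Reductive elimination may lose to β-hydride elimination of the alkylpalladium homoenolate, or oxidative addition into the hindered tetrasubstituted enol triflate may be too slow. The fallback sets out from 15 and returns at 17. Ring-opening iodination of the cyclopropanol with N-iodosuccinimide (CH2Cl2, 0 °C) should give the β-iodo ketone F1. F1 is then cyclized by nickel-catalysed reductive cross-electrophile coupling of the primary alkyl iodide with the enol triflate (NiBr2·glyme, 4,4′-di-tert-butyl-2,2′-bipyridine, Mn, DMA, rt). Radical capture at nickel replaces transmetalation of a homoenolate, and the same C5–C6 bond is formed.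

2. Step 10 (Kulinkovich reaction). The titanacyclopropane may add too slowly to the very hindered ester (α-branched and next to a quaternary carbon), or the Grignard reagent may attack the enol triflate at sulfur. The fallback sets out from 14 and returns at 17, bypassing 15. Half-reduction with iBu2AlH (CH2Cl2, −78 °C) should give the aldehyde F2, and vinylmagnesium bromide (THF, −78 °C) the allylic alcohol F3. Dess–Martin oxidation then gives the vinyl ketone F4. An intramolecular reductive Heck reaction (Pd(OAc)2, PPh3, HCO2H, Et3N, DMF, 60 °C) closes ring B: the alkenylpalladium species from the enol triflate adds to the enone β-carbon C6 and formate reduces the palladium enolate.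

3. Step 13 (hydrogenation of the C5=C6 alkene). The trisubstituted alkene flanked by two quaternary carbons may react too slowly, so that the cationic iridium catalyst deactivates, or the β,γ-unsaturated ketone may drift into conjugation. The fallback sets out from 18 and returns at 20. It is a radical hydrogenation by metal-hydride hydrogen atom transfer (Mn(dpm)3, PhSiH3, tert-butyl hydroperoxide, iPrOH, rt): hydrogen is transferred to C6 and the tertiary C5 radical then takes up hydrogen to give the thermodynamically preferred trans-fused decalin. The same NaOMe equilibration of C9 follows, and no new compound arises.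

**Further compounds**

F1 | step 11 | (4RS,7S)-4-[(1S)-1,3-dimethyl-2-(trifluoromethanesulfonyloxy)cyclohex-2-en-1-yl]-1-iodo-7-methyl-9-[(triisopropylsilyl)oxy]nonan-3-one | ICCC(=O)C(CC[C@H](C)CCO[Si](C(C)C)(C(C)C)C(C)C)[C@]1(C)CCCC(C)=C1OS(=O)(=O)C(F)(F)F
F2 | step 10 | (2RS,5S)-2-[(1S)-1,3-dimethyl-2-(trifluoromethanesulfonyloxy)cyclohex-2-en-1-yl]-5-methyl-7-[(triisopropylsilyl)oxy]heptanal | O=CC(CC[C@H](C)CCO[Si](C(C)C)(C(C)C)C(C)C)[C@]1(C)CCCC(C)=C1OS(=O)(=O)C(F)(F)F
F3 | step 10 | (3RS,4RS,7S)-4-[(1S)-1,3-dimethyl-2-(trifluoromethanesulfonyloxy)cyclohex-2-en-1-yl]-7-methyl-9-[(triisopropylsilyl)oxy]non-1-en-3-ol | C=CC(O)C(CC[C@H](C)CCO[Si](C(C)C)(C(C)C)C(C)C)[C@]1(C)CCCC(C)=C1OS(=O)(=O)C(F)(F)F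
F4 | step 10 | (4RS,7S)-4-[(1S)-1,3-dimethyl-2-(trifluoromethanesulfonyloxy)cyclohex-2-en-1-yl]-7-methyl-9-[(triisopropylsilyl)oxy]non-1-en-3-one | C=CC(=O)C(CC[C@H](C)CCO[Si](C(C)C)(C(C)C)C(C)C)[C@]1(C)CCCC(C)=C1OS(=O)(=O)C(F)(F)F
F0 | step 13 | none | none
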